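The dihydropyran ring is cut at C2–C3 and C4–C4a. C3 and C4 come from a two-carbon π unit, and the rest comes from the O-aryl oxocarbenium ion of camphenilone. The key step is a cationic [4+2] annulation of oxa-Povarov type. It ionises a spiro benzodioxinone, a temporary ring that ties the phloroglucinol oxygen and a carboxylate leaving group to spiro carbon C2, and takes up 4-methylpenta-1,3-diene. It exploits spiro C2 as a non-enolisable, ketone-level carbon of the norbornane ring that carbon nucleophiles attack on the exo face, leaving oxygen endo. It also exploits aromatic C4a, activated by three oxygens. Hydrogenation, decarboxylation and double formylation follow.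

Key step: step 4

Numbering used: chroman O1, C2 (spiro), C3, C4, C4a, C5–C8, C8a. Norbornane atoms carry the suffix n (C1n is the bridgehead next to C2, C3n is CMe2).

Assumption: commercial (1S,4R)-(−)-camphene is taken as enantiopure. Every stereocentre of the target derives from it, so material of lower optical purity would have to be enriched first, for example through a crystalline derivative of ketone 3.

Step 1
Reactants: 1 (1S,4R)-(−)-camphene
Product: 3 (1R,4S)-camphenilone (3,3-dimethylbicyclo[2.2.1]heptan-2-one), via secondary ozonide 2 (not isolated)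
Conditions: O3, CH2Cl2, −78 °C; then Me2S, −78 °C → rt
Reagents that add atoms: ozone [O-][O+]=O
Why: Ozonolysis (Criegee mechanism, reductive work-up) cleaves the only C=C bond and touches neither bridgehead, so both stereocentres of 1 pass unchanged into 3 (the descriptors change only because the numbering does).

Step 2
Reactants: 3 (1R,4S)-camphenilone; 4 2,4,6-trihydroxybenzoic acid
Product: 5 (1R,4S)-5',7'-dihydroxy-3,3-dimethylspiro[bicyclo[2.2.1]heptane-2,2'-[1,3]benzodioxin]-4'-one (either configuration at the spiro carbon)
Conditions: (CF3CO)2O, CF3CO2H, 0 °C → rt, 4 in excess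
Reagents that add atoms: none
Why: The known TFAA/TFA condensation of salicylic acids with ketones to 4H-1,3-benzodioxin-4-ones should apply because hemiketal formation at the hindered carbonyl is pulled forward by intramolecular acylation and 3 cannot enolise, while the new spiro centre, formed without control, is planarised again in step 4.

Step 3
Reactants: 5 dihydroxy spiro benzodioxinone
Product: 6 (1R,4S)-5',7'-bis(benzyloxy)-3,3-dimethylspiro[bicyclo[2.2.1]heptane-2,2'-[1,3]benzodioxin]-4'-one
Conditions: BnBr (2.5 equiv), K2CO3, DMF, 60 °C
Reagents that add atoms: benzyl bromide BrCc1ccccc1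
Why: Williamson ether synthesis on the two phenols (the chelated 5'-OH needs the warm DMF) runs under base, to which the acylal ring is inert, and no stereocentre is affected.

Step 4
Reactants: 6 bis(benzyloxy) spiro benzodioxinone; 7 4-methylpenta-1,3-diene
Product: 11 (1R,2R,4S,4'R)-5',7'-bis(benzyloxy)-3,3-dimethyl-4'-(2-methylprop-1-enyl)spiro[bicyclo[2.2.1]heptane-2,2'-chromane]-8'-carboxylic acid, via aryl oxocarbenium triflate 8 (not isolated), via dimethylallyl cation 9 (not isolated), via trimethylsilyl ester 10 (not isolated)
Conditions: Me3SiOTf (2 equiv), 2,6-di-tert-butyl-4-methylpyridine, 7 (5 equiv), CH2Cl2, −78 → −20 °C; aq NaHCO3, then citric acid to pH 4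
Reagents that add atoms: none
Why: Proposed new method: Me3SiOTf silylates the lactone carbonyl of 6 and the C2–O(acyl) bond ionises, since carboxylate is the better leaving group and the aryloxy group the better donor, which opens the temporary ring to aryl oxocarbenium ion 8, a cationic 2-oxadiene that cannot lose a proton because C2 lies between bridgehead C1n–H and quaternary C3n. The unsubstituted terminus of 7 adds to C2 to give dimethylallyl cation 9, whose secondary terminus is taken by the free aromatic carbon ortho to O1 (ortho, ortho and para to three oxygens) in a 6-exo-trig Friedel–Crafts closure of the dihydropyran ring, so that C2–C3 and C4–C4a arise in one operation as a stepwise formal [4+2]. The closest known reaction types are the oxa-Povarov reaction of aldehyde-derived aryl oxocarbenium ions with alkenes and the Lewis-acid opening of 1,3-dioxan-4-ones by π-nucleophiles with loss of carboxylate, neither of which has been shown for a ketone-derived spiro benzodioxinone or a 1,3-diene. Spiro C2 is controlled by the norbornane: the gem-dimethyl group burdens both faces alike, so the intrinsic exo preference of a 2-norbornyl sp2 carbon, seen in organometallic additions to camphenilone, should place C3 exo and O1 endo. C4 is controlled by a chair-like closure in which C3n and the isobutenyl group are both equatorial and hence cis, whereas closure at the tertiary allyl terminus would need an eight-membered ring that holds an E alkene. The step needs 7 to win over ring re-closure and over its own cationic oligomerisation, which the silyl capping of the carboxylate, the excess of 7, the low temperature and the hindered pyridine as proton trap are meant to secure.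

Step 5
Reactants: 11 bis(benzyloxy) isobutenyl chroman-8'-carboxylic acid
Product: 13 (1R,2R,4S,4'S)-3,3-dimethyl-4'-(2-methylpropyl)spiro[bicyclo[2.2.1]heptane-2,2'-chromane]-5',7'-diol, via dihydroxy acid 12 (not isolated)
Conditions: H2 (4 bar), Pd/C (10 wt%), EtOAc–EtOH, rt; filter; then dioxane–H2O, 95 °C
Reagents that add atoms: none
Why: Heterogeneous hydrogenation saturates the trisubstituted alkene and hydrogenolyses both benzyl ethers, after which the 2,4,6-trioxygenated benzoic acid 12 undergoes thermal protodecarboxylation; no stereocentre is formed, and the hydrogen pressure is meant to make saturation faster than alkene migration towards C4.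

Step 6
Reactants: 13 5',7'-dihydroxy spiro chroman
Product: 15 (1R,2R,4S,4'S)-5',7'-dihydroxy-3,3-dimethyl-4'-(2-methylpropyl)spiro[bicyclo[2.2.1]heptane-2,2'-chromane]-6',8'-dicarbaldehyde (target), via bis(alpha-chloro ether) 14 (not isolated)
Conditions: Cl2CHOMe (5 equiv), TiCl4 (5 equiv), CH2Cl2, −78 → 0 °C; then ice, 1 M HCl
Reagents that add atoms: dichloromethyl methyl ether COC(Cl)Cl; water O
Why: In this Rieche formylation the only two free aromatic positions, C6 and C8, are each ortho or para to three oxygens and should both react, while the low temperature and the endo-oriented, slowly ionising C2–O1 bond should keep the spiro ether and all four stereocentres intact.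

Compound list
1 | (1S,4R)-(−)-camphene, (1S,4R)-2,2-dimethyl-3-methylidenebicyclo[2.2.1]heptane | C=C1[C@@H]2CC[C@@H](C2)C1(C)C | starting material
2 | camphene secondary ozonide, spiro 1,2,4-trioxolane on C2 of the norbornane (spiro centre undefined) | C1OOC2(O1)[C@@H]3CC[C@@H](C3)C2(C)C | intermediate
3 | (1R,4S)-camphenilone, (1R,4S)-3,3-dimethylbicyclo[2.2.1]heptan-2-one | O=C1[C@@H]2CC[C@@H](C2)C1(C)C | intermediate
4 | 2,4,6-trihydroxybenzoic acid | OC(=O)c1c(O)cc(O)cc1O | starting material
5 | (1R,4S)-5',7'-dihydroxy-3,3-dimethylspiro[bicyclo[2.2.1]heptane-2,2'-[1,3]benzodioxin]-4'-one (spiro centre undefined) | O=C1OC2(Oc3cc(O)cc(O)c31)[C@@H]1CC[C@@H](C1)C2(C)C | intermediate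
6 | (1R,4S)-5',7'-bis(benzyloxy)-3,3-dimethylspiro[bicyclo[2.2.1]heptane-2,2'-[1,3]benzodioxin]-4'-one (spiro centre undefined) | O=C1OC2(Oc3cc(OCc4ccccc4)cc(OCc4ccccc4)c31)[C@@H]1CC[C@@H](C1)C2(C)C | intermediate
7 | 4-methylpenta-1,3-diene | C=CC=C(C)C | starting material
8 | O-[3,5-bis(benzyloxy)-2-(trimethylsilyloxycarbonyl)phenyl] oxocarbenium triflate of (1R,4S)-camphenilone | C[Si](C)(C)OC(=O)c1c(OCc2ccccc2)cc(OCc2ccccc2)cc1[O+]=C1[C@@H]2CC[C@@H](C2)C1(C)C.[O-]S(=O)(=O)C(F)(F)F | intermediate
9 | (E)-dimethylallyl cation (triflate) with the chain exo and the aryloxy group endo on C2 (1R,2R,4S) | C[C+](C)/C=C/C[C@@]1(Oc2cc(OCc3ccccc3)cc(OCc3ccccc3)c2C(=O)O[Si](C)(C)C)[C@@H]2CC[C@@H](C2)C1(C)C.[O-]S(=O)(=O)C(F)(F)F | intermediate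
10 | trimethylsilyl ester of acid 11 | CC(C)=C[C@H]1C[C@@]2(Oc3c(C(=O)O[Si](C)(C)C)c(OCc4ccccc4)cc(OCc4ccccc4)c31)[C@@H]1CC[C@@H](C1)C2(C)C | intermediate
11 | (1R,2R,4S,4'R)-5',7'-bis(benzyloxy)-3,3-dimethyl-4'-(2-methylprop-1-enyl)spiro[bicyclo[2.2.1]heptane-2,2'-chromane]-8'-carboxylic acid | CC(C)=C[C@H]1C[C@@]2(Oc3c(C(O)=O)c(OCc4ccccc4)cc(OCc4ccccc4)c31)[C@@H]1CC[C@@H](C1)C2(C)C | intermediate
12 | (1R,2R,4S,4'S)-5',7'-dihydroxy-3,3-dimethyl-4'-(2-methylpropyl)spiro[bicyclo[2.2.1]heptane-2,2'-chromane]-8'-carboxylic acid | CC(C)C[C@H]1C[C@@]2(Oc3c(C(O)=O)c(O)cc(O)c31)[C@@H]1CC[C@@H](C1)C2(C)C | intermediate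
13 | (1R,2R,4S,4'S)-3,3-dimethyl-4'-(2-methylpropyl)spiro[bicyclo[2.2.1]heptane-2,2'-chromane]-5',7'-diol | CC(C)C[C@H]1C[C@@]2(Oc3cc(O)cc(O)c31)[C@@H]1CC[C@@H](C1)C2(C)C | intermediate
14 | 6',8'-bis[chloro(methoxy)methyl] derivative of 13 (chloro ether centres undefined) | CC(C)C[C@H]1C[C@@]2(Oc3c(C(Cl)OC)c(O)c(C(Cl)OC)c(O)c31)[C@@H]1CC[C@@H](C1)C2(C)C | intermediate
15 | (1R,2R,4S,4'S)-5',7'-dihydroxy-3,3-dimethyl-4'-(2-methylpropyl)spiro[bicyclo[2.2.1]heptane-2,2'-chromane]-6',8'-dicarbaldehyde | CC(C)C[C@H]1C[C@@]2(Oc3c(C=O)c(O)c(C=O)c(O)c31)[C@@H]1CC[C@@H](C1)C2(C)C | target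

Total step count: 6. Longest linear sequence: 6 (1 → 15).

Steps most likely to fail

Step 4 (Proposed new method).
- **Risk:** Capture of the hindered cation by the diene may be too slow. Re-closure of the temporary ring, cationic oligomerisation of the diene or Wagner–Meerwein drift of the norbornyl framework could then take over. The facial selectivity of the closure at C4 may also be poor.
- **Fallback:** This uses known chemistry, sets out from 1 and comes back to the route at 15. Alkene 1 is heated with 2,4,6-trihydroxybenzene-1,3-dicarbaldehyde F1 and 3-methylbutanal F2 (NaOAc, AcOH, 80 °C). Knoevenagel condensation forms the ortho-quinone methide F3, which adds to the exocyclic alkene of 1 in an inverse-demand hetero-Diels–Alder reaction.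
- **Cost:** This variant builds the pyran ring through C3–C4 and O1–C2. It therefore gives up the exo carbon attack that sets the spiro centre. The isomers at C2 and C4 would have to be separated by chromatography.

Step 2.
- **Risk:** Addition to the hindered carbonyl may be so sluggish that acid 4 is lost to decarboxylation or trifluoroacetylation before the ring closes.
- **Fallback:** This sets out from 3 and comes back at 5. The ketone is first activated as camphenilone dimethyl ketal F4 (HC(OMe)3, MeOH, cat. TsOH). F4 is then exchanged with 4 (cat. camphorsulfonic acid, CH2Cl2, 5 Å molecular sieves, 40 °C). Carbonyl addition is thereby replaced by capture of a preformed, strain-relieved oxocarbenium ion.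

Step 6.
- **Risk:** TiCl4, chelated between the new C8 formyl group and O1, may ionise the tertiary C2–O1 bond with ring opening and skeletal rearrangement. The reaction may also stall after the first formylation.
- **Fallback:** This sets out from 13 and comes back at 15 without new isolated compounds. It is a Casnati–Skattebøl ortho-formylation (MgCl2, Et3N, paraformaldehyde, MeCN, reflux). The acid-bound carbocation equivalent is replaced by magnesium phenoxide-directed hydroxymethylation and hydride-transfer oxidation under basic conditions.

Further compounds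
F1 | step 4 | 2,4,6-trihydroxybenzene-1,3-dicarbaldehyde | O=Cc1c(O)c(C=O)c(O)cc1O
F2 | step 4 | 3-methylbutanal | CC(C)CC=O
F3 | step 4 | ortho-quinone methide, 2,4-dihydroxy-5-(3-methylbutylidene)-6-oxocyclohexa-1,3-diene-1,3-dicarbaldehyde | CC(C)CC=C1C(=O)C(C=O)=C(O)C(C=O)=C1O
F4 | step 2 | camphenilone dimethyl ketal, (1R,4S)-2,2-dimethoxy-3,3-dimethylbicyclo[2.2.1]heptane | COC1(OC)[C@@H]2CC[C@@H](C2)C1(C)C
F0 | step 6 | none | none
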